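Compound numbers used throughout: 1–4 are the ring A series, 5–8 the ring B/C series, 9 the aryllithium, 10–15 the coupled series and 16 the target. Ring A is the ring with the free carboxyl, ring B the middle ring, ring C the terminal ring.

## The problem

Target 16 is a linear trimer of gallic acid whose three benzenoid rings are held together only by two aryl ester (depside) bonds. O4 of ring A is acylated by the carboxyl of ring B, and one meta oxygen of ring B (O5) is acylated by the carboxyl of ring C. There is no stereocenter, so nothing has to be controlled in space; the whole difficulty is regiochemical. O4 of ring A is the most hindered oxygen of that ring, flanked by the oxygens on C3 and C5. O5 of ring B has to be told apart from the equivalent O3 and from the more acidic O4. Both links are aryl esters that bases and nucleophiles cleave or transesterify. Once a hydroxyl next to an ester oxygen is free, the acyl group can also move between neighbouring oxygens, and the free polyphenol oxidises in air under basic conditions. All phenols therefore have to stay masked until a final, neutral step. The feature that makes the key step possible is C4 of ring A: it has oxygen on both ortho carbons (C3 and C5), so an aryl group attached through C4 is an excellent migrating group. The A–B ester can thus be made by inserting oxygen into a C4(ring A)–carbonyl carbon bond instead of acylating a hindered phenol.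

## Retrosynthesis

**16 from 15.** The seven O–benzyl bonds are cut last. Benzyl ethers are the only phenol protection that can be removed under neutral, non-nucleophilic conditions; methyl ethers would need Lewis acids that endanger the esters, and acyl groups would need base. Hydrogenolysis of acid 15 is asked only to leave two aryl esters alone.

**15 from 12 through 14 and 13.** The carboxyl of ring A is traced back to a silyloxymethyl group: acid 15 from aldehyde 14, alcohol 13 and silyl ether 12. No skeletal bond is cut here. The cost is three steps. The gain is that C1 of ring A is an alkyl-type substituent during the two steps that need it: it tolerates the aryllithium, and it keeps ring A electron-rich for the migration.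

**12 from 11 (key disconnection).** The oxygen between C4 of ring A and the ring B carbonyl is removed, which turns depside 12 into diaryl ketone 11. The neighbouring cut, through the acyl–oxygen bond, would require acylation of a phenol flanked by two benzyloxy groups with a large acid. The chosen cut uses those same two ortho oxygens as the reason ring A migrates. The precursor is simpler by one heteroatom link, and the position of the future ester is fixed by a C–C bond. The forward reaction must insert oxygen on the ring A side only and must spare benzyl ethers, a silyl ether and the ring C ester.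

**11 from 4 and 8 through 10 and 9.** The ketone is cut at the bond between the carbonyl carbon and C4 of ring A. This gives aryllithium 9, made from bromide 4, and aldehyde 8, joined as carbinol 10 and then oxidised. Carbon–carbon bond formation by addition of a small aryl anion to an aldehyde is not sensitive to the crowding at C4. An aldehyde is preferred to an acid chloride or amide because it is the most electrophilic partner and cannot add twice. Ring C is already in place in 8, which keeps the route convergent and puts an electron-withdrawing acyloxy group on ring B before the migration. The forward reaction must add to the aldehyde faster than to the aryl ester.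

**8 from 6 and 7; 6 from 5.** The ring C ester is an unhindered phenol–acid condensation between phenol 6 and commercial acid 7. Phenol 6 comes from 3,4,5-trihydroxybenzaldehyde 5 by benzylation of O4 and one of the two equivalent meta oxygens. This is the one place where a symmetric triol has to be differentiated, and the order of acidity (O4 first) decides it.

**4 from 1 through 3 and 2.** Bromide 4 comes from commercial methyl 4-bromo-3,5-dihydroxybenzoate 1 by benzylation (2), ester reduction (3) and silylation. The bromine of 1 marks C4 unambiguously, so no regiochemical question arises on ring A.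

## Roads not taken

**Alternative 1:** Ring B would be built and not bought.
- **Cut:** the C1–C6 and C2–C3 bonds of ring B, leading to 3,4-bis(benzyloxy)furan A2 and the propiolate ester A3 of the benzyl-protected ring A phenol.
- **Forward key step:** A2 and A3 would combine in a thermal Diels–Alder reaction to the oxygen-bridged adduct A4. Acid would open and aromatise A4 in the same flask to the A–B phenol A1. Acylation with 7 and hydrogenolysis would follow.
- **Merits:** the free hydroxyl of ring B appears at one defined position, so no statistical protection of a symmetric triol is needed. The hindered phenol is acylated by a very small acyl group. The carboxyl is carried as a benzyl ester, so the endgame is short.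
- **Weak points:** A2 is an electron-rich, acid- and air-sensitive furan that needs several steps of its own. Furan cycloadditions are reversible. The aryl propiolate A3 is an activated ester and a Michael acceptor. The direction in which the bridge of A4 opens decides between the gallate pattern and a salicylate pattern. Cation stability favours the wanted direction, but this is an argument and not a structural guarantee.
- **Comparison:** this road is better on ring B regiochemistry and on the number of steps after the key step. The chosen plan sets against it three stable commercial benzenoids, routine steps and an A–B link whose position is fixed by the bromine of 1.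

**Alternative 2:** The ring C ester would be made by carbonylation.
- **Cut:** the C1(ring C)–carbonyl and carbonyl–O bonds, going back to 1,2,3-tris(benzyloxy)-5-bromobenzene A6, carbon monoxide A7 and the phenol A1.
- **Forward key step:** a palladium-catalysed aryloxycarbonylation with an amine base would give the octabenzyl compound A5, one hydrogenolysis away from 16.
- **Merits:** convergent, with a one-step endgame.
- **Weak points:** oxidative addition of zerovalent palladium to the electron-rich bromide A6 is slow. At the temperature this requires, the phenoxide of A1 can attack the aryl ester of another molecule, which scrambles the depside. Above all, the bond being made is the easiest one in the molecule: acid 7 forms it in one ordinary esterification. The hard problems, the hindered A–B ester and the differentiation of ring B, are passed on unsolved to the synthesis of A1.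
- **Comparison:** this road ends one step after its key step, against four in the chosen plan. The chosen plan spends those steps where the difficulty lies.

**Alternative 3:** Ring A would be folded from an open chain.
- **Cut:** the C1–C2 bond of ring A, giving the acyloxy triketo ester A9.
- **Forward key step:** base and a magnesium salt would bring the terminal methyl carbon of A9 onto the C2 keto group; loss of water would give the 3,5-dihydroxy-4-acyloxybenzoate A8.
- **Merits:** the hindered ester oxygen is acylated while still on an open chain. Ring A appears with its hydroxyls free and its carboxyl already a benzyl ester, so only hydrogenolysis remains.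
- **Weak points:** A9 is a heavily enolised polycarbonyl chain with an acyloxy group between two ketones. It is prone to O-cyclisation to pyranones, to acyl shift onto neighbouring enol oxygens and to retro-Claisen cleavage. The carbanion is needed at the least acidic position. No simple building blocks lead to A9 with the large B–C aroyl group in place. The product A8 has free hydroxyls on both sides of the new ester in the presence of an amine, which is the situation in which the aroyl group moves from O4 to O3.
- **Comparison:** on paper this road has the fewest steps after the key step and no protecting groups on ring A. The chosen plan sets against it isolable, stable intermediates and phenols that stay masked until the end.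

Key step: step 8

Remark on the chemistry: carbinol 10 is formed as a racemate and its only stereocenter is removed in step 7, so no configuration is specified; compounds 1, 5 and 7 are taken as purchased.

## Route

Step 1
Reactants: 1 methyl 4-bromo-3,5-dihydroxybenzoate
Product: 2 methyl 3,5-bis(benzyloxy)-4-bromobenzoate
Conditions: BnBr, K2CO3, DMF, 60 °C
Reagents that add atoms: benzyl bromide, BrCc1ccccc1
Why: Williamson ether synthesis on both phenoxides; the methyl ester and the aryl bromide are inert to K2CO3 in DMF.

Step 2
Reactants: 2 methyl 3,5-bis(benzyloxy)-4-bromobenzoate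
Product: 3 [3,5-bis(benzyloxy)-4-bromophenyl]methanol
Conditions: i-Bu2AlH, CH2Cl2, −78 → 0 °C; aq. potassium sodium tartrate
Reagents that add atoms: none
Why: Aluminium hydride reduction of the ester to the primary alcohol; at low temperature the aryl bromide and the benzyl ethers are not touched.

Step 3
Reactants: 3 [3,5-bis(benzyloxy)-4-bromophenyl]methanol
Product: 4 {[3,5-bis(benzyloxy)-4-bromophenyl]methoxy}(tert-butyl)dimethylsilane
Conditions: TBSCl, imidazole, DMF, rt
Reagents that add atoms: tert-butyldimethylsilyl chloride, CC(C)(C)[Si](C)(C)Cl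
Why: Standard silylation of a primary alcohol; it removes the acidic proton before the organolithium step and keeps C1 of ring A an alkyl-type substituent.

Step 4
Reactants: 5 3,4,5-trihydroxybenzaldehyde
Product: 6 3,4-bis(benzyloxy)-5-hydroxybenzaldehyde
Conditions: BnBr (2 equiv), K2CO3 (2 equiv), DMF, N2, 0 °C → rt
Reagents that add atoms: benzyl bromide, BrCc1ccccc1
Why: Williamson ether synthesis under stoichiometric control; the hydroxyl para to the formyl group is the most acidic and reacts first, and the second benzyl group can only enter one of two equivalent meta positions, so a single dibenzyl ether should form and be separable from mono- and tribenzyl ethers.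

Step 5
Reactants: 6 3,4-bis(benzyloxy)-5-hydroxybenzaldehyde; 7 3,4,5-tris(benzyloxy)benzoic acid
Product: 8 2,3-bis(benzyloxy)-5-formylphenyl 3,4,5-tris(benzyloxy)benzoate
Conditions: DCC, DMAP (cat.), CH2Cl2, 0 °C → rt
Reagents that add atoms: none
Why: Steglich esterification of the only free hydroxyl by the acylpyridinium derived from 7; the aldehyde and the benzyl ethers do not take part.

Step 6
Reactants: 4 {[3,5-bis(benzyloxy)-4-bromophenyl]methoxy}(tert-butyl)dimethylsilane; 8 2,3-bis(benzyloxy)-5-formylphenyl 3,4,5-tris(benzyloxy)benzoate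
Product: 10 2,3-bis(benzyloxy)-5-[(2,6-bis(benzyloxy)-4-{[(tert-butyldimethylsilyl)oxy]methyl}phenyl)(hydroxy)methyl]phenyl 3,4,5-tris(benzyloxy)benzoate (racemic), via aryllithium 9 (not isolated)
Conditions: 4, n-BuLi (1.0 equiv relative to 8), THF, −78 °C; cannulated into 8, THF, −78 °C; AcOH, −78 °C
Reagents that add atoms: none
Why: Bromine–lithium exchange followed by 1,2-addition of the aryllithium to the aldehyde; the aldehyde is far more electrophilic than the aryl ester at −78 °C, inverse addition keeps it in excess over the organolithium, and a cold acidic quench prevents the alkoxide from attacking an ester; the new stereocenter is not controlled and is removed in step 7.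

Step 7
Reactants: 10 2,3-bis(benzyloxy)-5-[(2,6-bis(benzyloxy)-4-{[(tert-butyldimethylsilyl)oxy]methyl}phenyl)(hydroxy)methyl]phenyl 3,4,5-tris(benzyloxy)benzoate
Product: 11 5-(2,6-bis(benzyloxy)-4-{[(tert-butyldimethylsilyl)oxy]methyl}benzoyl)-2,3-bis(benzyloxy)phenyl 3,4,5-tris(benzyloxy)benzoate
Conditions: Dess–Martin periodinane, CH2Cl2, rt
Reagents that add atoms: none
Why: Dess–Martin oxidation of a secondary diaryl carbinol to the diaryl ketone under near-neutral conditions that leave the silyl ether, the benzyl ethers and the aryl ester untouched.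

Step 8
Reactants: 11 5-(2,6-bis(benzyloxy)-4-{[(tert-butyldimethylsilyl)oxy]methyl}benzoyl)-2,3-bis(benzyloxy)phenyl 3,4,5-tris(benzyloxy)benzoate
Product: 12 2,6-bis(benzyloxy)-4-{[(tert-butyldimethylsilyl)oxy]methyl}phenyl 3,4-bis(benzyloxy)-5-{[3,4,5-tris(benzyloxy)benzoyl]oxy}benzoate
Conditions: (CF3CO)2O, urea·H2O2, Na2HPO4, CH2Cl2, 0 °C → rt
Reagents that add atoms: trifluoroperacetic acid, OOC(=O)C(F)(F)F (formed in the flask from trifluoroacetic anhydride, O=C(OC(=O)C(F)(F)F)C(F)(F)F, and urea–hydrogen peroxide, OO.NC(N)=O)
Why: This is a Baeyer–Villiger oxidation: trifluoroperacetic acid adds to the ketone carbonyl of 11 to give a tetrahedral peroxy adduct. The aryl group lying anti to the O–O bond then shifts from carbon to oxygen as trifluoroacetate leaves, which creates the C4(ring A)–O and O–carbonyl bonds in one event. The closest known reaction type is the oxidation of unsymmetrical benzophenones to aryl benzoates with this peracid, in which the more electron-rich aryl group migrates. No ring closes and no stereocenter is formed. The selectivity needed is migration of ring A rather than ring B; the migrating carbon of ring A has oxygen lone pairs on both ortho carbons and an alkyl-type group para, all of which stabilise the positive charge that develops on the migrating ring. Ring B offers only a para benzyloxy group that is twisted out of conjugation by its two ortho oxygen neighbours, while its two meta oxygens, one of them an acyloxy group, withdraw inductively; ring A is also the bulkier group and should prefer the position anti to the leaving group. Na2HPO4 takes up trifluoroacetic acid, which protects the silyl ether and restrains acid-promoted hydroxylation of the alkoxy arenes, and a small excess of peracid at 0 °C limits over-oxidation of the product. The silyloxymethyl group at C1 of ring A, in place of an ester, is what keeps the para position of the migrating ring from being electron-poor.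

Step 9
Reactants: 12 2,6-bis(benzyloxy)-4-{[(tert-butyldimethylsilyl)oxy]methyl}phenyl 3,4-bis(benzyloxy)-5-{[3,4,5-tris(benzyloxy)benzoyl]oxy}benzoate
Product: 13 2,6-bis(benzyloxy)-4-(hydroxymethyl)phenyl 3,4-bis(benzyloxy)-5-{[3,4,5-tris(benzyloxy)benzoyl]oxy}benzoate
Conditions: HF·pyridine, THF/pyridine, 0 °C → rt
Reagents that add atoms: none
Why: Fluoride-driven desilylation of a primary silyl ether; the reagent is not basic, so no alkoxide is formed that could attack the two aryl esters.

Step 10
Reactants: 13 2,6-bis(benzyloxy)-4-(hydroxymethyl)phenyl 3,4-bis(benzyloxy)-5-{[3,4,5-tris(benzyloxy)benzoyl]oxy}benzoate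
Product: 14 2,6-bis(benzyloxy)-4-formylphenyl 3,4-bis(benzyloxy)-5-{[3,4,5-tris(benzyloxy)benzoyl]oxy}benzoate
Conditions: Dess–Martin periodinane, CH2Cl2, rt
Reagents that add atoms: none
Why: Dess–Martin oxidation of a primary benzylic alcohol stops cleanly at the aldehyde and uses no halogen-based oxidant that could attack the activated positions of ring A.

Step 11
Reactants: 14 2,6-bis(benzyloxy)-4-formylphenyl 3,4-bis(benzyloxy)-5-{[3,4,5-tris(benzyloxy)benzoyl]oxy}benzoate
Product: 15 3,5-bis(benzyloxy)-4-({3,4-bis(benzyloxy)-5-[3,4,5-tris(benzyloxy)benzoyloxy]benzoyl}oxy)benzoic acid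
Conditions: NaClO2, NaH2PO4, 2-methyl-2-butene, t-BuOH/THF/H2O, 0 °C → rt
Reagents that add atoms: sodium chlorite, [Na+].[O-]Cl=O
Why: Pinnick oxidation of the aryl aldehyde to the acid at mildly acidic pH, which the aryl esters tolerate; 2-methyl-2-butene traps the hypochlorous acid that would otherwise chlorinate the electron-rich rings.

Step 12
Reactants: 15 3,5-bis(benzyloxy)-4-({3,4-bis(benzyloxy)-5-[3,4,5-tris(benzyloxy)benzoyloxy]benzoyl}oxy)benzoic acid
Product: 16 3,5-dihydroxy-4-({3,4-dihydroxy-5-[(3,4,5-trihydroxybenzoyl)oxy]benzoyl}oxy)benzoic acid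
Conditions: H2 (1 atm), Pd/C, THF, rt
Reagents that add atoms: none
Why: Catalytic hydrogenolysis of the seven benzyl ethers over palladium; the aryl esters are not benzylic C–O bonds and the neutral, aprotic medium gives the freed ortho-hydroxyls no base or nucleophile with which to move or cleave the acyl groups.

## Compound list

1 | methyl 4-bromo-3,5-dihydroxybenzoate | COC(=O)c1cc(O)c(Br)c(O)c1 | starting material
2 | methyl 3,5-bis(benzyloxy)-4-bromobenzoate | COC(=O)c1cc(OCc2ccccc2)c(Br)c(OCc2ccccc2)c1 | intermediate
3 | [3,5-bis(benzyloxy)-4-bromophenyl]methanol | OCc1cc(OCc2ccccc2)c(Br)c(OCc2ccccc2)c1 | intermediate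
4 | {[3,5-bis(benzyloxy)-4-bromophenyl]methoxy}(tert-butyl)dimethylsilane | CC(C)(C)[Si](C)(C)OCc1cc(OCc2ccccc2)c(Br)c(OCc2ccccc2)c1 | intermediate
5 | 3,4,5-trihydroxybenzaldehyde | O=Cc1cc(O)c(O)c(O)c1 | starting material
6 | 3,4-bis(benzyloxy)-5-hydroxybenzaldehyde | O=Cc1cc(O)c(OCc2ccccc2)c(OCc2ccccc2)c1 | intermediate
7 | 3,4,5-tris(benzyloxy)benzoic acid | O=C(O)c1cc(OCc2ccccc2)c(OCc2ccccc2)c(OCc2ccccc2)c1 | starting material
8 | 2,3-bis(benzyloxy)-5-formylphenyl 3,4,5-tris(benzyloxy)benzoate | O=Cc1cc(OCc2ccccc2)c(OCc2ccccc2)c(OC(=O)c2cc(OCc3ccccc3)c(OCc3ccccc3)c(OCc3ccccc3)c2)c1 | intermediate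
9 | (2,6-bis(benzyloxy)-4-{[(tert-butyldimethylsilyl)oxy]methyl}phenyl)lithium | CC(C)(C)[Si](C)(C)OCc1cc(OCc2ccccc2)c([Li])c(OCc2ccccc2)c1 | intermediate
10 | 2,3-bis(benzyloxy)-5-[(2,6-bis(benzyloxy)-4-{[(tert-butyldimethylsilyl)oxy]methyl}phenyl)(hydroxy)methyl]phenyl 3,4,5-tris(benzyloxy)benzoate (racemic) | CC(C)(C)[Si](C)(C)OCc1cc(OCc2ccccc2)c(C(O)c2cc(OCc3ccccc3)c(OCc3ccccc3)c(OC(=O)c3cc(OCc4ccccc4)c(OCc4ccccc4)c(OCc4ccccc4)c3)c2)c(OCc2ccccc2)c1 | intermediate
11 | 5-(2,6-bis(benzyloxy)-4-{[(tert-butyldimethylsilyl)oxy]methyl}benzoyl)-2,3-bis(benzyloxy)phenyl 3,4,5-tris(benzyloxy)benzoate | CC(C)(C)[Si](C)(C)OCc1cc(OCc2ccccc2)c(C(=O)c2cc(OCc3ccccc3)c(OCc3ccccc3)c(OC(=O)c3cc(OCc4ccccc4)c(OCc4ccccc4)c(OCc4ccccc4)c3)c2)c(OCc2ccccc2)c1 | intermediate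
12 | 2,6-bis(benzyloxy)-4-{[(tert-butyldimethylsilyl)oxy]methyl}phenyl 3,4-bis(benzyloxy)-5-{[3,4,5-tris(benzyloxy)benzoyl]oxy}benzoate | CC(C)(C)[Si](C)(C)OCc1cc(OCc2ccccc2)c(OC(=O)c2cc(OCc3ccccc3)c(OCc3ccccc3)c(OC(=O)c3cc(OCc4ccccc4)c(OCc4ccccc4)c(OCc4ccccc4)c3)c2)c(OCc2ccccc2)c1 | intermediate
13 | 2,6-bis(benzyloxy)-4-(hydroxymethyl)phenyl 3,4-bis(benzyloxy)-5-{[3,4,5-tris(benzyloxy)benzoyl]oxy}benzoate | OCc1cc(OCc2ccccc2)c(OC(=O)c2cc(OCc3ccccc3)c(OCc3ccccc3)c(OC(=O)c3cc(OCc4ccccc4)c(OCc4ccccc4)c(OCc4ccccc4)c3)c2)c(OCc2ccccc2)c1 | intermediate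
14 | 2,6-bis(benzyloxy)-4-formylphenyl 3,4-bis(benzyloxy)-5-{[3,4,5-tris(benzyloxy)benzoyl]oxy}benzoate | O=Cc1cc(OCc2ccccc2)c(OC(=O)c2cc(OCc3ccccc3)c(OCc3ccccc3)c(OC(=O)c3cc(OCc4ccccc4)c(OCc4ccccc4)c(OCc4ccccc4)c3)c2)c(OCc2ccccc2)c1 | intermediate
15 | 3,5-bis(benzyloxy)-4-({3,4-bis(benzyloxy)-5-[3,4,5-tris(benzyloxy)benzoyloxy]benzoyl}oxy)benzoic acid | O=C(O)c1cc(OCc2ccccc2)c(OC(=O)c2cc(OCc3ccccc3)c(OCc3ccccc3)c(OC(=O)c3cc(OCc4ccccc4)c(OCc4ccccc4)c(OCc4ccccc4)c3)c2)c(OCc2ccccc2)c1 | intermediate
16 | 3,5-dihydroxy-4-({3,4-dihydroxy-5-[(3,4,5-trihydroxybenzoyl)oxy]benzoyl}oxy)benzoic acid | O=C(O)c1cc(O)c(OC(=O)c2cc(O)c(O)c(OC(=O)c3cc(O)c(O)c(O)c3)c2)c(O)c1 | target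

## Step count and risks

Total step count: 12. Longest linear sequence: 10 steps (steps 1, 2, 3, 6, 7, 8, 9, 10, 11, 12 from compound 1).

**Step 8 (key step).** Three things may go wrong. Peracid addition to the crowded, doubly aryl-flanked carbonyl may be slow, so that electrophilic hydroxylation of the benzyloxy-substituted rings overtakes oxygen insertion; ring A after insertion is the most exposed. Migration of ring B may compete if its para benzyloxy group donates more than expected. The silyl ether may be lost if the buffer is overwhelmed.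

Fallback: make the A–B ester by acylation, setting out from 4 and 8 and returning at 12.
- Aryllithium 9, generated from 4 as in step 6, would be trapped with B(OMe)3 to give dimethyl (2,6-bis(benzyloxy)-4-{[(tert-butyldimethylsilyl)oxy]methyl}phenyl)boronate F1.
- Oxidation of F1 with H2O2/NaOH would give 2,6-bis(benzyloxy)-4-{[(tert-butyldimethylsilyl)oxy]methyl}phenol F2.
- Aldehyde 8 would be oxidised under the conditions of step 11 to 3,4-bis(benzyloxy)-5-{[3,4,5-tris(benzyloxy)benzoyl]oxy}benzoic acid F3.
- F3 would be converted with oxalyl chloride and catalytic DMF into 3,4-bis(benzyloxy)-5-{[3,4,5-tris(benzyloxy)benzoyl]oxy}benzoyl chloride F4.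
- F4 would acylate F2 (Et3N, DMAP, CH2Cl2) to give 12.

**Step 6.** The aryllithium may attack the aryl ester of 8, or the galloyl group may be transferred to the new alkoxide, if mixing is poor or the temperature rises. Warming could also let the aryllithium deprotonate a neighbouring benzylic position.

Fallback: bring in ring C after the C–C bond is made, setting out from 6 and 4 and returning at 11.
- Phenol 6 would be allylated (allyl bromide, K2CO3) to 3-(allyloxy)-4,5-bis(benzyloxy)benzaldehyde F5.
- Addition of 9 would give [3-(allyloxy)-4,5-bis(benzyloxy)phenyl](2,6-bis(benzyloxy)-4-{[(tert-butyldimethylsilyl)oxy]methyl}phenyl)methanol F6.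
- Dess–Martin oxidation would give [3-(allyloxy)-4,5-bis(benzyloxy)phenyl](2,6-bis(benzyloxy)-4-{[(tert-butyldimethylsilyl)oxy]methyl}phenyl)methanone F7.
- Deallylation with Pd(PPh3)4 (zerovalent palladium) and morpholine would give [3,4-bis(benzyloxy)-5-hydroxyphenyl](2,6-bis(benzyloxy)-4-{[(tert-butyldimethylsilyl)oxy]methyl}phenyl)methanone F8.
- Esterification of F8 with 7 under the conditions of step 5 would give 11.

**Step 4.** Alkylation may not stop cleanly at the dibenzyl stage, leaving a statistical spread over mono-, di- and tribenzyl ethers. The pyrogallol unit may also oxidise in air under base.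

Fallback: differentiate the two meta oxygens by acylation, setting out from 5 and returning at 8.
- Selective benzylation of the most acidic hydroxyl with BnCl, NaHCO3 and NaI in DMF would give 4-(benzyloxy)-3,5-dihydroxybenzaldehyde F9.
- Acylation of this symmetric diol with one equivalent of 7 (DCC, DMAP) can give only one monoester, 2-(benzyloxy)-5-formyl-3-hydroxyphenyl 3,4,5-tris(benzyloxy)benzoate F10.
- Benzylation of the remaining phenol of F10 under neutral Mitsunobu conditions (BnOH, PPh3, diisopropyl azodicarboxylate) would give 8.

**Step 12.** Cleavage of seven benzyl ethers may stall before completion. Once hydroxyls next to the ester oxygens are free, acyl migration between neighbouring oxygens or solvolysis of the depside links may set in during a long reaction or during isolation.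

Fallback: non-reductive debenzylation of 15 with BCl3 and pentamethylbenzene as cation scavenger in CH2Cl2 at −78 °C. It sets out from 15 and gives 16 directly, with no new intermediate.

## Further compounds

F1 | step 8 | dimethyl (2,6-bis(benzyloxy)-4-{[(tert-butyldimethylsilyl)oxy]methyl}phenyl)boronate | CC(C)(C)[Si](C)(C)OCc1cc(OCc2ccccc2)c(B(OC)OC)c(OCc2ccccc2)c1
F2 | step 8 | 2,6-bis(benzyloxy)-4-{[(tert-butyldimethylsilyl)oxy]methyl}phenol | CC(C)(C)[Si](C)(C)OCc1cc(OCc2ccccc2)c(O)c(OCc2ccccc2)c1
F3 | step 8 | 3,4-bis(benzyloxy)-5-{[3,4,5-tris(benzyloxy)benzoyl]oxy}benzoic acid | O=C(O)c1cc(OCc2ccccc2)c(OCc2ccccc2)c(OC(=O)c2cc(OCc3ccccc3)c(OCc3ccccc3)c(OCc3ccccc3)c2)c1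
F4 | step 8 | 3,4-bis(benzyloxy)-5-{[3,4,5-tris(benzyloxy)benzoyl]oxy}benzoyl chloride | O=C(Cl)c1cc(OCc2ccccc2)c(OCc2ccccc2)c(OC(=O)c2cc(OCc3ccccc3)c(OCc3ccccc3)c(OCc3ccccc3)c2)c1
F5 | step 6 | 3-(allyloxy)-4,5-bis(benzyloxy)benzaldehyde | C=CCOc1cc(C=O)cc(OCc2ccccc2)c1OCc1ccccc1
F6 | step 6 | [3-(allyloxy)-4,5-bis(benzyloxy)phenyl](2,6-bis(benzyloxy)-4-{[(tert-butyldimethylsilyl)oxy]methyl}phenyl)methanol (racemic) | CC(C)(C)[Si](C)(C)OCc1cc(OCc2ccccc2)c(C(O)c2cc(OCC=C)c(OCc3ccccc3)c(OCc3ccccc3)c2)c(OCc2ccccc2)c1
F7 | step 6 | [3-(allyloxy)-4,5-bis(benzyloxy)phenyl](2,6-bis(benzyloxy)-4-{[(tert-butyldimethylsilyl)oxy]methyl}phenyl)methanone | CC(C)(C)[Si](C)(C)OCc1cc(OCc2ccccc2)c(C(=O)c2cc(OCC=C)c(OCc3ccccc3)c(OCc3ccccc3)c2)c(OCc2ccccc2)c1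
F8 | step 6 | [3,4-bis(benzyloxy)-5-hydroxyphenyl](2,6-bis(benzyloxy)-4-{[(tert-butyldimethylsilyl)oxy]methyl}phenyl)methanone | CC(C)(C)[Si](C)(C)OCc1cc(OCc2ccccc2)c(C(=O)c2cc(O)c(OCc3ccccc3)c(OCc3ccccc3)c2)c(OCc2ccccc2)c1
F9 | step 4 | 4-(benzyloxy)-3,5-dihydroxybenzaldehyde | O=Cc1cc(O)c(OCc2ccccc2)c(O)c1
F10 | step 4 | 2-(benzyloxy)-5-formyl-3-hydroxyphenyl 3,4,5-tris(benzyloxy)benzoate | O=Cc1cc(O)c(OCc2ccccc2)c(OC(=O)c2cc(OCc3ccccc3)c(OCc3ccccc3)c(OCc3ccccc3)c2)c1
F0 | step 12 | none | none
A1 | alternative 1 | benzyl 3,5-bis(benzyloxy)-4-{[3,4-bis(benzyloxy)-5-hydroxybenzoyl]oxy}benzoate | O=C(OCc1ccccc1)c1cc(OCc2ccccc2)c(OC(=O)c2cc(OCc3ccccc3)c(OCc3ccccc3)c(O)c2)c(OCc2ccccc2)c1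
A2 | alternative 1 | 3,4-bis(benzyloxy)furan | c1ccc(cc1)COc1cocc1OCc1ccccc1
A3 | alternative 1 | benzyl 3,5-bis(benzyloxy)-4-(prop-2-ynoyloxy)benzoate | C#CC(=O)Oc1c(OCc2ccccc2)cc(C(=O)OCc2ccccc2)cc1OCc1ccccc1
A4 | alternative 1 | 2,6-bis(benzyloxy)-4-[(benzyloxy)carbonyl]phenyl 5,6-bis(benzyloxy)-7-oxabicyclo[2.2.1]hepta-2,5-diene-2-carboxylate (racemic) | O=C(Oc1c(OCc2ccccc2)cc(C(=O)OCc2ccccc2)cc1OCc1ccccc1)C1=CC2OC1C(OCc1ccccc1)=C2OCc1ccccc1
A5 | alternative 2 | benzyl 3,5-bis(benzyloxy)-4-({3,4-bis(benzyloxy)-5-[3,4,5-tris(benzyloxy)benzoyloxy]benzoyl}oxy)benzoate | O=C(OCc1ccccc1)c1cc(OCc2ccccc2)c(OC(=O)c2cc(OCc3ccccc3)c(OCc3ccccc3)c(OC(=O)c3cc(OCc4ccccc4)c(OCc4ccccc4)c(OCc4ccccc4)c3)c2)c(OCc2ccccc2)c1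
A6 | alternative 2 | 1,2,3-tris(benzyloxy)-5-bromobenzene | Brc1cc(OCc2ccccc2)c(OCc2ccccc2)c(OCc2ccccc2)c1
A7 | alternative 2 | carbon monoxide | [C-]#[O+]
A8 | alternative 3 | benzyl 3,5-dihydroxy-4-({3,4-bis(benzyloxy)-5-[3,4,5-tris(benzyloxy)benzoyloxy]benzoyl}oxy)benzoate | O=C(OCc1ccccc1)c1cc(O)c(OC(=O)c2cc(OCc3ccccc3)c(OCc3ccccc3)c(OC(=O)c3cc(OCc4ccccc4)c(OCc4ccccc4)c(OCc4ccccc4)c3)c2)c(O)c1
A9 | alternative 3 | benzyl 5-({3,4-bis(benzyloxy)-5-[3,4,5-tris(benzyloxy)benzoyloxy]benzoyl}oxy)-2,4,6-trioxoheptanoate | CC(=O)C(OC(=O)c1cc(OCc2ccccc2)c(OCc2ccccc2)c(OC(=O)c2cc(OCc3ccccc3)c(OCc3ccccc3)c(OCc3ccccc3)c2)c1)C(=O)CC(=O)C(=O)OCc1ccccc1
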